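# Total synthesis proposal for CNP0109452.1 by an intramolecular chromium carbene–alkyne–CO benzannulation

## Analysis of the target

- **Ring system.** The target is a 19-membered ansa lactam. A C1–C15 chain bridges the meta positions C16 and C20 of a 1,4-hydroquinone (OH on C18 and C21); the lactam nitrogen sits on C20 and the benzylic methoxy carbon C15 on C16.
- **Stereocentres.** There are seven: 6S, 7S, 10S, 11R, 12S, 14S, 15R. In zigzag terms they are 6,7-syn (OMe/O-carbamoyl), 10,11-syn (Me/OMe), 11,12-anti (OMe/OMe), 12,14-anti (OMe/Me) and 14,15-syn (Me/OMe). The C6/C7 pair is insulated from the C10–C15 array by the C8=C9 alkene.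
- **Alkenes.** All three are Z as drawn: the conjugated 2Z,4Z dienamide and the trisubstituted 8Z alkene.
- **Sensitive groups.** The amidohydroquinone oxidises in air to the quinone. The primary allylic carbamate at C7 and the (Z,Z)-dienamide (isomerised by acid, base, light or heat) also limit the late conditions.
- **What is hard.** The difficulties are the macrocycle, the contiguous C16–C21–C20 substitution of the arene, and telling one oxygen (C7) apart from four methyl ethers.
- **Feature that carries the strategy.** C21, a phenol carbon, lies between the two ring carbons that hold the ansa chain, and the second oxygen is para to it at C18. A chromium carbene–alkyne–CO benzannulation creates exactly this pattern around its CO-derived carbon. C16/C17 can therefore come from a terminal alkyne, C18–C20 from a β-amidovinyl methoxycarbene, and C21 from a carbonyl ligand.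

## Retrosynthetic reasoning

**End game (42 back to 37).** The hydroquinone 42 is made last by reducing quinone 41, because it is the most air-sensitive compound of the route. The carbamate is put on the C7 alcohol 39 only after the ring exists, since a free carbamate NH2 would compete with the amide in the carbene-forming step. The C18 oxygen arrives as a methyl ether in 37 and is unmasked by oxidising the p-methoxyphenol to quinone 38. Desilylation of 38 is planned under acidic fluoride, because a quinone does not tolerate basic fluoride.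

**Arene and ansa ring together (37 back to 35).** Three bonds are cut at once: C17–C18, C16–C21 and C20–C21. This removes the arene and the macrocycle in one operation and leaves an open chain that ends in a terminal alkyne (C16–C17) and a chromium methoxy(β-amidovinyl)carbene (C18–C20). The forward reaction has to insert the alkyne with C17 toward the carbene carbon, insert one CO, and close the six-membered ring onto C20. No other disconnection of the arene gives a precursor without a preformed benzene ring.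

**Carbene from amide (35 back to 33 and 4).** The N–C20 bond is cut. Forward, the primary dienamide 33 adds in conjugate fashion to an ethynyl(methoxy)carbene complex. The parent ethynyl complex does not keep, so it is released in the flask from the storable silyl-capped complex 4, which comes from 1 and 2 by the classical acylate/alkylation sequence.

**Dienamide (33 back to 26).** C2=C3 and C4=C5 are cut, each as a Z-selective phosphonate olefination of an aldehyde (29, then 26), with the ester 30 converted into the amide through acid 31. Making the two Z alkenes one at a time from aldehydes gives independent control of each geometry; a one-step diene construction would not.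

**C6–C7 (26 back to 21 and 23).** A syn glycolate aldol sets both oxygen-bearing centres in one step under auxiliary control. Cutting here keeps C7 as a free hydroxyl that can be silylated at once, which is how it is kept distinct from the four methyl ethers. The thioimide is reduced directly to aldehyde 26.

**C8=C9 (21 back to 18).** The trisubstituted Z alkene is cut to the α-methyl aldehyde 18 and a two-carbon phosphonate. A Z-selective olefination is the shortest reliable way to place C7 cis to C10.

**C10–C11 (18 back to 14).** A syn crotyl transfer to the α-methoxy aldehyde 14 sets the 10,11-syn pair under reagent control. The vinyl group is the latent C9 aldehyde.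

**C11–C12 (14 back to 10).** The α-methoxy aldehyde is cut to aldehyde 10 and a vinyl unit: enantioselective vinyl addition sets C12, methylation fixes the ether, and alkene cleavage gives C11.

**C14–C15 (10 back to 5).** A first syn crotyl transfer to the ynal 5 sets the 14,15-syn pair and delivers the alkyne that the key step needs. Hydroboration of the vinyl group then gives C12 at the aldehyde level. The chain is thus grown from the alkyne end toward C1, each stereocentre being set next to the carbonyl just made.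

## Alternatives that were turned down

**Alternative 1:** The C8=C9 bond is cut. Forward, the C7 and C11 hydroxyls of two fragments are tied through a diisopropylsilylene to give the tethered diene A2, and ring-closing metathesis with the second-generation Grubbs catalyst RuCl2(PCy3)(H2IMes)(CHPh) closes the eight-membered silaketal A1.
- For: the small ring enforces the Z geometry of the trisubstituted alkene, and the union is convergent. On these two points it is stronger than the linear Z-selective olefination used here (step 12).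
- Against: it solves only one alkene. The macrocycle and the amide still need a separate ring closure, and the arene with its bromide must be carried from the start. After the tether is removed, the C7 and C11 hydroxyls are both free and must be told apart, because one becomes a methyl ether and the other the carbamate. Metathesis to a trisubstituted alkene flanked by two branched allylic carbons in a medium ring is slow.
- Comparison: the chosen route differentiates C7 from the outset (silyl ether from the aldol) and spends its key step on the arene and the large ring.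

**Alternative 2:** The C4–C5 bond is cut at the alkyne level. Forward, the methyl-capped diyne A4 undergoes ring-closing alkyne metathesis with Mo(CC6H4OMe)(OSiPh3)3 and molecular sieves to give the enyne lactam A3, and Z-selective semireduction then gives the 4Z alkene.
- For: alkyne metathesis is a dependable way to close large rings, it tolerates the ethers and the silyl ether, and semireduction gives the 4Z geometry with high certainty. As a ring closure it is better precedented than the chosen step.
- Against: the ring closure forms only the macrocycle. The fully substituted aniline fragment has to be made and carried through the whole sequence, the anilide N–H and the conjugated enyne sit next to the reacting alkyne, and the semireduction must stop at a (Z,Z)-diene inside a strained ring. The hydroquinone then appears as its dimethyl ether, which is harder to oxidise than the p-methoxyphenol 37.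
- Comparison: the chosen route accepts more risk in one step, but that step also builds the arene.

**Alternative 3:** The N–C20 bond is cut. Forward, the primary dienamide of the aryl bromide A6 is coupled intramolecularly under CuI, N,N'-dimethylethylenediamine and K2CO3 to give the macrolactam A5.
- For: it uses the same kind of seco primary amide as the chosen route and relies on a known type of amidation, so the risk of the ring closure is lower.
- Against: the aryl bromide is flanked by an ortho methoxy group, and the coupling needs base and heat, conditions under which the (Z,Z)-dienamide can isomerise. The bromoarene must survive every organometallic step of the chain synthesis. The product is again the dimethyl ether.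
- Comparison: the chosen strategy avoids carrying any arene; its alkyne is inert to all chain-building steps, and it delivers the monomethyl ether, which a mild oxidant converts into the quinone.

Key step: step 26

## Forward synthesis

Assumption: the double-bond geometries are taken exactly as drawn (2Z, 4Z, 8Z), so all three olefinations are chosen for Z selectivity.

Step 1
Reactants: 1 ethynyltrimethylsilane; 2 chromium hexacarbonyl, Cr(CO)6
Product: 4 pentacarbonyl[methoxy(trimethylsilylethynyl)carbene]chromium, via lithium acyl chromate 3 (not isolated)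
Conditions: n-BuLi, THF, −78 °C; Cr(CO)6, −78 → 0 °C; MeOTf, CH2Cl2, −40 → 0 °C
Reagents that add atoms: methyl trifluoromethanesulfonate, COS(=O)(=O)C(F)(F)F
Why: Fischer carbene synthesis: the lithium acetylide adds to a carbonyl ligand of zerovalent chromium and the acylate oxygen is methylated by the hard electrophile; the silyl cap makes the alkynylcarbene complex storable.

Step 2
Reactants: 5 3-(trimethylsilyl)prop-2-ynal
Product: 6 (3R,4S)-4-methyl-1-(trimethylsilyl)hex-5-en-1-yn-3-ol
Conditions: (Z)-crotyl-B(Ipc)2 [cis-2-butene, KOt-Bu, n-BuLi, THF, −78 → −45 °C; (+)-Ipc2BOMe from (−)-α-pinene; BF3·OEt2], −78 °C; then NaBO3·4H2O, THF/H2O, 20 °C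
Reagents that add atoms: (Z)-crotyldiisopinocampheylborane (from (−)-α-pinene), C/C=C\CB([C@H]1C[C@H]2C[C@@H]([C@@H]1C)C2(C)C)[C@H]1C[C@H]2C[C@@H]([C@@H]1C)C2(C)C
Why: Brown crotylboration through a closed chair transition state: the Z-crotyl geometry gives the 14,15-syn relationship, and the isopinocampheyl groups of the (−)-α-pinene series select the aldehyde face that gives 15R,14S.

Step 3
Reactants: 6 (3R,4S)-4-methyl-1-(trimethylsilyl)hex-5-en-1-yn-3-ol
Product: 7 [(3R,4S)-3-methoxy-4-methylhex-5-en-1-yn-1-yl]trimethylsilane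
Conditions: Me3OBF4, 1,8-bis(dimethylamino)naphthalene, CH2Cl2, 0 → 20 °C
Reagents that add atoms: trimethyloxonium tetrafluoroborate, C[O+](C)C.F[B-](F)(F)F
Why: O-methylation with a Meerwein salt and a hindered amine base; no alkoxide is formed, so the alkynylsilane and the propargylic centre are not at risk.

Step 4
Reactants: 7 [(3R,4S)-3-methoxy-4-methylhex-5-en-1-yn-1-yl]trimethylsilane
Product: 9 (3S,4R)-4-methoxy-3-methyl-6-(trimethylsilyl)hex-5-yn-1-ol, via B-alkyl-9-borabicyclononane 8 (not isolated)
Conditions: 9-BBN, THF, 0 → 20 °C; then 30% H2O2, aq. NaOAc, 0 → 20 °C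
Reagents that add atoms: hydrogen peroxide, OO
Why: Anti-Markovnikov hydroboration–oxidation; 9-BBN reacts with the monosubstituted alkene far faster than with the internal silylalkyne, and the buffered oxidation spares the C–Si bond.

Step 5
Reactants: 9 (3S,4R)-4-methoxy-3-methyl-6-(trimethylsilyl)hex-5-yn-1-ol
Product: 10 (3S,4R)-4-methoxy-3-methyl-6-(trimethylsilyl)hex-5-ynal
Conditions: Dess–Martin periodinane, NaHCO3, CH2Cl2, 0 → 20 °C
Reagents that add atoms: none
Why: Dess–Martin oxidation of a primary alcohol under buffered, non-epimerising conditions; the aldehyde has no α-stereocentre.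

Step 6
Reactants: 10 (3S,4R)-4-methoxy-3-methyl-6-(trimethylsilyl)hex-5-ynal
Product: 11 (3S,5S,6R)-6-methoxy-5-methyl-8-(trimethylsilyl)oct-1-en-7-yn-3-ol
Conditions: (CH2=CH)2Zn, (2R)-(+)-3-exo-(dimethylamino)isoborneol (5 mol%), toluene/Et2O, 0 °C
Reagents that add atoms: divinylzinc, C=C[Zn]C=C
Why: Amino-alcohol-catalysed enantioselective vinylzinc addition to an aldehyde; the (+)-ligand directs the vinyl group to the Re face and so sets C12 as S under catalyst control, the remote C14 centre having little influence.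

Step 7
Reactants: 11 (3S,5S,6R)-6-methoxy-5-methyl-8-(trimethylsilyl)oct-1-en-7-yn-3-ol
Product: 12 [(3R,4S,6S)-3,6-dimethoxy-4-methyloct-7-en-1-yn-1-yl]trimethylsilane
Conditions: Me3OBF4, 1,8-bis(dimethylamino)naphthalene, CH2Cl2, 0 → 20 °C
Reagents that add atoms: trimethyloxonium tetrafluoroborate, C[O+](C)C.F[B-](F)(F)F
Why: Neutral O-methylation of the allylic alcohol as in step 3; the C12 configuration is untouched.

Step 8
Reactants: 12 [(3R,4S,6S)-3,6-dimethoxy-4-methyloct-7-en-1-yn-1-yl]trimethylsilane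
Product: 14 (2S,4S,5R)-2,5-dimethoxy-4-methyl-7-(trimethylsilyl)hept-6-ynal, via terminal diol 13 (not isolated)
Conditions: OsO4 (2 mol%), NaIO4, 2,6-lutidine, dioxane/H2O, 20 °C
Reagents that add atoms: sodium periodate (terminal oxidant; supplies the carbonyl oxygen by way of OsO4), [Na+].[O-]I(=O)(=O)=O
Why: Johnson–Lemieux dihydroxylation–cleavage; OsO4 does not attack the silylalkyne, and the lutidine buffer keeps the α-methoxy aldehyde from epimerising; it is used crude.

Step 9
Reactants: 14 (2S,4S,5R)-2,5-dimethoxy-4-methyl-7-(trimethylsilyl)hept-6-ynal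
Product: 15 (3S,4R,5S,7S,8R)-5,8-dimethoxy-3,7-dimethyl-10-(trimethylsilyl)dec-1-en-9-yn-4-ol
Conditions: (Z)-crotyl-B(Ipc)2 [cis-2-butene, KOt-Bu, n-BuLi, THF, −78 → −45 °C; (+)-Ipc2BOMe from (−)-α-pinene; BF3·OEt2], −78 °C; then NaBO3·4H2O, THF/H2O, 20 °C
Reagents that add atoms: (Z)-crotyldiisopinocampheylborane (from (−)-α-pinene), C/C=C\CB([C@H]1C[C@H]2C[C@@H]([C@@H]1C)C2(C)C)[C@H]1C[C@H]2C[C@@H]([C@@H]1C)C2(C)C
Why: Second Brown crotylboration: the Z-crotyl reagent gives the 10,11-syn pair and the same isopinocampheyl series gives 10S,11R; the α-methoxy group of 14 favours the same 11,12-anti product (Felkin/Cornforth), so reagent and substrate should be matched.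

Step 10
Reactants: 15 (3S,4R,5S,7S,8R)-5,8-dimethoxy-3,7-dimethyl-10-(trimethylsilyl)dec-1-en-9-yn-4-ol
Product: 16 [(3R,4S,6S,7R,8S)-3,6,7-trimethoxy-4,8-dimethyldec-9-en-1-yn-1-yl]trimethylsilane
Conditions: Me3OBF4, 1,8-bis(dimethylamino)naphthalene, CH2Cl2, 0 → 20 °C
Reagents that add atoms: trimethyloxonium tetrafluoroborate, C[O+](C)C.F[B-](F)(F)F
Why: Neutral O-methylation of the hindered secondary alcohol; this installs the third of the four methyl ethers.

Step 11
Reactants: 16 [(3R,4S,6S,7R,8S)-3,6,7-trimethoxy-4,8-dimethyldec-9-en-1-yn-1-yl]trimethylsilane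
Product: 18 (2R,3R,4S,6S,7R)-3,4,7-trimethoxy-2,6-dimethyl-9-(trimethylsilyl)non-8-ynal, via terminal diol 17 (not isolated)
Conditions: OsO4 (2 mol%), NaIO4, 2,6-lutidine, dioxane/H2O, 20 °C
Reagents that add atoms: sodium periodate (terminal oxidant; supplies the carbonyl oxygen by way of OsO4), [Na+].[O-]I(=O)(=O)=O
Why: Johnson–Lemieux cleavage of the vinyl group to the C9 aldehyde; C10 keeps its configuration (its descriptor changes to R only because the new CHO outranks C11), and the aldehyde is used at once.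

Step 12
Reactants: 18 (2R,3R,4S,6S,7R)-3,4,7-trimethoxy-2,6-dimethyl-9-(trimethylsilyl)non-8-ynal
Product: 19 methyl (2Z,4S,5R,6S,8S,9R)-5,6,9-trimethoxy-2,4,8-trimethyl-11-(trimethylsilyl)undec-2-en-10-ynoate
Conditions: (CF3CH2O)2P(O)CH(CH3)CO2Me, KN(SiMe3)2, 18-crown-6, THF, −78 °C
Reagents that add atoms: methyl 2-[bis(2,2,2-trifluoroethoxy)phosphoryl]propanoate, COC(=O)C(C)P(=O)(OCC(F)(F)F)OCC(F)(F)F
Why: Still–Gennari olefination: the electron-poor phosphonate eliminates quickly from the kinetic adduct and gives the Z trisubstituted enoate (C7 cis to C10); at −78 °C the α-methyl aldehyde is not epimerised by the weakly basic phosphonate anion.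

Step 13
Reactants: 19 methyl (2Z,4S,5R,6S,8S,9R)-5,6,9-trimethoxy-2,4,8-trimethyl-11-(trimethylsilyl)undec-2-en-10-ynoate
Product: 20 (2Z,4S,5R,6S,8S,9R)-5,6,9-trimethoxy-2,4,8-trimethyl-11-(trimethylsilyl)undec-2-en-10-yn-1-ol
Conditions: i-Bu2AlH, CH2Cl2, −78 °C
Reagents that add atoms: none
Why: 1,2-Reduction of the enoate to the allylic alcohol by i-Bu2AlH; alkene geometry and the silylalkyne are unaffected at low temperature.

Step 14
Reactants: 20 (2Z,4S,5R,6S,8S,9R)-5,6,9-trimethoxy-2,4,8-trimethyl-11-(trimethylsilyl)undec-2-en-10-yn-1-ol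
Product: 21 (2Z,4S,5R,6S,8S,9R)-5,6,9-trimethoxy-2,4,8-trimethyl-11-(trimethylsilyl)undec-2-en-10-ynal
Conditions: Dess–Martin periodinane, NaHCO3, CH2Cl2, 0 °C
Reagents that add atoms: none
Why: Buffered Dess–Martin oxidation of the allylic alcohol; the α-methyl substituent slows Z to E isomerisation of the enal, which is used without storage.

Step 15
Reactants: 22 (R)-4-benzylthiazolidine-2-thione
Product: 23 (R)-4-benzyl-3-(methoxyacetyl)thiazolidine-2-thione
Conditions: MeOCH2COCl, Et3N, CH2Cl2, 0 °C
Reagents that add atoms: methoxyacetyl chloride, COCC(Cl)=O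
Why: N-acylation of the thiazolidinethione auxiliary with an acid chloride; this gives the glycolate unit that will become C5–C6 with its methoxy group.

Step 16
Reactants: 21 (2Z,4S,5R,6S,8S,9R)-5,6,9-trimethoxy-2,4,8-trimethyl-11-(trimethylsilyl)undec-2-en-10-ynal; 23 (R)-4-benzyl-3-(methoxyacetyl)thiazolidine-2-thione
Product: 24 (R)-4-benzyl-3-[(2R,3S,4Z,6S,7R,8S,10S,11R)-3-hydroxy-2,7,8,11-tetramethoxy-4,6,10-trimethyl-13-(trimethylsilyl)tridec-4-en-12-ynoyl]thiazolidine-2-thione
Conditions: TiCl4, i-Pr2NEt, N-methyl-2-pyrrolidone, CH2Cl2, 0 → −78 °C; then 21, −78 °C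
Reagents that add atoms: none
Why: Titanium-enolate aldol of an N-glycolylthiazolidinethione in the Evans-syn mode (non-chelated transition state in the presence of the pyrrolidone): the Z-enolate gives the 6,7-syn pair, and the (R)-auxiliary fixes the absolute sense that becomes 6S,7S in the target; the remote C10 centre has no say.

Step 17
Reactants: 24 (R)-4-benzyl-3-[(2R,3S,4Z,6S,7R,8S,10S,11R)-3-hydroxy-2,7,8,11-tetramethoxy-4,6,10-trimethyl-13-(trimethylsilyl)tridec-4-en-12-ynoyl]thiazolidine-2-thione
Product: 25 (R)-4-benzyl-3-[(2R,3S,4Z,6S,7R,8S,10S,11R)-3-(tert-butyldimethylsilyloxy)-2,7,8,11-tetramethoxy-4,6,10-trimethyl-13-(trimethylsilyl)tridec-4-en-12-ynoyl]thiazolidine-2-thione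
Conditions: TBSOTf, 2,6-lutidine, CH2Cl2, −78 → 0 °C
Reagents that add atoms: tert-butyldimethylsilyl trifluoromethanesulfonate, CC(C)(C)[Si](C)(C)OS(=O)(=O)C(F)(F)F
Why: Silylation of the hindered allylic alcohol with the silyl triflate; this marks C7 as the one oxygen that will not become a methyl ether and prevents retro-aldol cleavage.

Step 18
Reactants: 25 (R)-4-benzyl-3-[(2R,3S,4Z,6S,7R,8S,10S,11R)-3-(tert-butyldimethylsilyloxy)-2,7,8,11-tetramethoxy-4,6,10-trimethyl-13-(trimethylsilyl)tridec-4-en-12-ynoyl]thiazolidine-2-thione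
Product: 26 (2R,3S,4Z,6S,7R,8S,10S,11R)-3-(tert-butyldimethylsilyloxy)-2,7,8,11-tetramethoxy-4,6,10-trimethyl-13-(trimethylsilyl)tridec-4-en-12-ynal
Conditions: i-Bu2AlH, CH2Cl2, −78 °C
Reagents that add atoms: none
Why: Direct reduction of the N-acylthiazolidinethione to the aldehyde: the tetrahedral aluminium adduct is stable at −78 °C and collapses on work-up, releasing the auxiliary 22.

Step 19
Reactants: 26 (2R,3S,4Z,6S,7R,8S,10S,11R)-3-(tert-butyldimethylsilyloxy)-2,7,8,11-tetramethoxy-4,6,10-trimethyl-13-(trimethylsilyl)tridec-4-en-12-ynal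
Product: 27 methyl (2Z,4S,5S,6Z,8S,9R,10S,12S,13R)-5-(tert-butyldimethylsilyloxy)-4,9,10,13-tetramethoxy-6,8,12-trimethyl-15-(trimethylsilyl)pentadeca-2,6-dien-14-ynoate
Conditions: (CF3CH2O)2P(O)CH2CO2Me, KN(SiMe3)2, 18-crown-6, THF, −78 °C
Reagents that add atoms: methyl 2-[bis(2,2,2-trifluoroethoxy)phosphoryl]acetate, COC(=O)CP(=O)(OCC(F)(F)F)OCC(F)(F)F
Why: Still–Gennari olefination sets the C4=C5 alkene as Z; the α-methoxy aldehyde is consumed at −78 °C before it can epimerise.

Step 20
Reactants: 27 methyl (2Z,4S,5S,6Z,8S,9R,10S,12S,13R)-5-(tert-butyldimethylsilyloxy)-4,9,10,13-tetramethoxy-6,8,12-trimethyl-15-(trimethylsilyl)pentadeca-2,6-dien-14-ynoate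
Product: 28 (2Z,4S,5S,6Z,8S,9R,10S,12S,13R)-5-(tert-butyldimethylsilyloxy)-4,9,10,13-tetramethoxy-6,8,12-trimethyl-15-(trimethylsilyl)pentadeca-2,6-dien-14-yn-1-ol
Conditions: i-Bu2AlH, CH2Cl2, −78 °C
Reagents that add atoms: none
Why: 1,2-Reduction of the Z-enoate to the Z-allylic alcohol; the silyl ether and silylalkyne are inert.

Step 21
Reactants: 28 (2Z,4S,5S,6Z,8S,9R,10S,12S,13R)-5-(tert-butyldimethylsilyloxy)-4,9,10,13-tetramethoxy-6,8,12-trimethyl-15-(trimethylsilyl)pentadeca-2,6-dien-14-yn-1-ol
Product: 29 (2Z,4S,5S,6Z,8S,9R,10S,12S,13R)-5-(tert-butyldimethylsilyloxy)-4,9,10,13-tetramethoxy-6,8,12-trimethyl-15-(trimethylsilyl)pentadeca-2,6-dien-14-ynal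
Conditions: Dess–Martin periodinane, NaHCO3, CH2Cl2, 0 °C
Reagents that add atoms: none
Why: Buffered Dess–Martin oxidation to the (Z)-enal; it is filtered cold and taken directly into the next olefination to limit Z to E isomerisation.

Step 22
Reactants: 29 (2Z,4S,5S,6Z,8S,9R,10S,12S,13R)-5-(tert-butyldimethylsilyloxy)-4,9,10,13-tetramethoxy-6,8,12-trimethyl-15-(trimethylsilyl)pentadeca-2,6-dien-14-ynal
Product: 30 methyl (2Z,4Z,6S,7S,8Z,10S,11R,12S,14S,15R)-7-(tert-butyldimethylsilyloxy)-6,11,12,15-tetramethoxy-2,8,10,14-tetramethyl-17-(trimethylsilyl)heptadeca-2,4,8-trien-16-ynoate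
Conditions: (CF3CH2O)2P(O)CH(CH3)CO2Me, KN(SiMe3)2, 18-crown-6, THF, −78 °C
Reagents that add atoms: methyl 2-[bis(2,2,2-trifluoroethoxy)phosphoryl]propanoate, COC(=O)C(C)P(=O)(OCC(F)(F)F)OCC(F)(F)F
Why: Third Still–Gennari olefination, now with the α-methyl phosphonate, sets the 2Z trisubstituted alkene (C1 cis to C4) and completes the (2Z,4Z)-dienoate.

Step 23
Reactants: 30 methyl (2Z,4Z,6S,7S,8Z,10S,11R,12S,14S,15R)-7-(tert-butyldimethylsilyloxy)-6,11,12,15-tetramethoxy-2,8,10,14-tetramethyl-17-(trimethylsilyl)heptadeca-2,4,8-trien-16-ynoate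
Product: 31 (2Z,4Z,6S,7S,8Z,10S,11R,12S,14S,15R)-7-(tert-butyldimethylsilyloxy)-6,11,12,15-tetramethoxy-2,8,10,14-tetramethylheptadeca-2,4,8-trien-16-ynoic acid
Conditions: LiOH, THF/MeOH/H2O, 20 → 40 °C; then 0.5 M HCl to pH 4
Reagents that add atoms: water, O
Why: Saponification of the hindered methyl ester; the same hydroxide/methanol medium cleaves the alkynyl C–Si bond, so the terminal alkyne for the key step is freed in the same operation, while the secondary silyl ether survives.

Step 24
Reactants: 31 (2Z,4Z,6S,7S,8Z,10S,11R,12S,14S,15R)-7-(tert-butyldimethylsilyloxy)-6,11,12,15-tetramethoxy-2,8,10,14-tetramethylheptadeca-2,4,8-trien-16-ynoic acid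
Product: 33 (2Z,4Z,6S,7S,8Z,10S,11R,12S,14S,15R)-7-(tert-butyldimethylsilyloxy)-6,11,12,15-tetramethoxy-2,8,10,14-tetramethylheptadeca-2,4,8-trien-16-ynamide, via isobutyl mixed anhydride 32 (not isolated)
Conditions: i-BuOCOCl, N-methylmorpholine, THF, −15 °C; then NH3 (0.5 M in dioxane), −15 → 20 °C
Reagents that add atoms: ammonia, N
Why: Mixed-anhydride amidation; activation and aminolysis at low temperature avoid isomerisation of the (Z,Z)-diene, and ammonia attacks the less hindered, more electrophilic acyl carbon of the dienoyl group.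

Step 25
Reactants: 33 (2Z,4Z,6S,7S,8Z,10S,11R,12S,14S,15R)-7-(tert-butyldimethylsilyloxy)-6,11,12,15-tetramethoxy-2,8,10,14-tetramethylheptadeca-2,4,8-trien-16-ynamide; 4 pentacarbonyl[methoxy(trimethylsilylethynyl)carbene]chromium
Product: 35 pentacarbonyl{(2E)-3-[(2Z,4Z,6S,7S,8Z,10S,11R,12S,14S,15R)-7-(tert-butyldimethylsilyloxy)-6,11,12,15-tetramethoxy-2,8,10,14-tetramethylheptadeca-2,4,8-trien-16-ynoylamino]-1-methoxyprop-2-enylidene}chromium, via ethynyl(methoxy)carbene complex 34 (not isolated)
Conditions: 4 (1.5 equiv), KF, 18-crown-6, THF, −40 → 0 °C; pH 7 buffer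
Reagents that add atoms: none
Why: Aza-Michael addition of an N–H nucleophile to an alkynyl(alkoxy)carbene complex, the reaction type by which amines give β-aminovinyl carbenes. Fluoride cleaves the very labile alkynyl C–Si bond of 4 to release the parent ethynyl complex 34 in the flask and acts as the base that lets the weakly nucleophilic amide add at the β-carbon. The E enamide is expected, and its geometry does not matter later.

Step 26
Reactants: 35 pentacarbonyl{(2E)-3-[(2Z,4Z,6S,7S,8Z,10S,11R,12S,14S,15R)-7-(tert-butyldimethylsilyloxy)-6,11,12,15-tetramethoxy-2,8,10,14-tetramethylheptadeca-2,4,8-trien-16-ynoylamino]-1-methoxyprop-2-enylidene}chromium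
Product: 37 19-membered ansa lactam (2Z,4Z,8Z; 6S,7S,10S,11R,12S,14S,15R) with C7 tert-butyldimethylsilyl ether plus C18 methyl ether plus C21 phenol, via tricarbonylchromium arene complex 36 (not isolated)
Conditions: THF (0.001 M, slow addition of 35), 65 °C, Ar; then air, MeCN, 20 °C
Reagents that add atoms: none
Why: Proposed new method: thermal loss of one cis CO from the zerovalent chromium carbene lets the tethered terminal alkyne bind and insert into the Cr=C18 bond with its unsubstituted carbon C17 next to the carbene carbon (C17–C18); CO then inserts to give a chromium-bound dienylketene (C16–C21), and 6π electrocyclisation onto the enamide carbon C20 followed by tautomerisation gives the phenol as its Cr(CO)3 complex 36, which air sets free. The closest known reaction is the intramolecular Dötz benzannulation of alkenyl(alkoxy)carbene complexes that carry a remote alkyne on the β-carbon, which gives metacyclophanes; a β-acylamino group on the vinyl carbene is the untested element. The benzene ring closes by the electrocyclisation of the C21=C16–C17=C18–C19=C20 array, and the 19-membered ansa ring closes in the alkyne-insertion event that joins the chain end to C18 and is completed by the C16–C21 bond. No stereocentre is formed and the conditions are neutral, so the seven existing centres and the three Z alkenes are not touched. Three selectivities are needed. Regiochemistry: a terminal alkyne places its substituted carbon (C16, with the bulky C15 ether) beside the CO-derived carbon, and the long flexible tether imposes no opposite bias. CO insertion over the five-membered-ring channel typical of β-aminovinyl carbenes: the N-acyl group makes nitrogen a weak donor, and chromium with a methoxy carbene in an ether solvent favours the phenol pathway. Ring closure over oligomerisation: slow addition at about 0.001 M; the C19=C20 geometry does not matter because C20 is sp3 in the cyclohexadienone before it aromatises.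

Step 27
Reactants: 37 19-membered ansa lactam with C7 silyl ether plus C18 methyl ether plus C21 phenol
Product: 38 ansa benzoquinone lactam with C7 tert-butyldimethylsilyl ether (C18 and C21 carbonyls)
Conditions: (NH4)2Ce(NO3)6, MeCN/H2O, 0 °C
Reagents that add atoms: water, O
Why: Oxidative demethylation of a p-methoxyphenol by tetravalent cerium: two one-electron oxidations, capture of the oxocarbenium ion at C18 by water, and loss of methanol give the p-quinone; a free phenol makes this much easier than for a dimethyl ether, so the alkenes are spared.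

Step 28
Reactants: 38 ansa benzoquinone lactam with C7 tert-butyldimethylsilyl ether
Product: 39 ansa benzoquinone lactam with free C7 hydroxyl
Conditions: HF·pyridine, pyridine/THF, 0 → 20 °C
Reagents that add atoms: none
Why: Acidic fluoride cleaves the secondary silyl ether; a buffered acidic reagent is chosen because the quinone and the dienamide do not tolerate basic fluoride.

Step 29
Reactants: 39 ansa benzoquinone lactam with free C7 hydroxyl
Product: 41 ansa benzoquinone lactam with C7 carbamate (2Z,4Z,8Z; 6S,7S,10S,11R,12S,14S,15R), via N-trichloroacetyl carbamate 40 (not isolated)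
Conditions: Cl3CC(O)NCO, CH2Cl2, 0 °C; then neutral Al2O3, 20 °C
Reagents that add atoms: trichloroacetyl isocyanate, O=C=NC(=O)C(Cl)(Cl)Cl
Why: The acyl isocyanate carbamoylates the only free hydroxyl; the activating trichloroacetyl group is then hydrolysed on neutral alumina, which avoids alkoxide that could add to the quinone.

Step 30
Reactants: 41 ansa benzoquinone lactam with C7 carbamate
Product: 42 CNP0109452.1 (hydroquinone; 2Z,4Z,8Z; 6S,7S,10S,11R,12S,14S,15R)
Conditions: Na2S2O4, EtOAc/H2O, 20 °C, Ar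
Reagents that add atoms: none
Why: Two-electron reduction of the p-quinone to the hydroquinone by dithionite in a two-phase system; nothing else in the molecule is reducible under these conditions, and the product is handled under argon.

## Compound list

1 | ethynyltrimethylsilane | C#C[Si](C)(C)C | starting material
2 | chromium hexacarbonyl | O=C=[Cr](=C=O)(=C=O)(=C=O)(=C=O)=C=O | starting material
3 | lithium pentacarbonyl[3-(trimethylsilyl)propynoyl]chromate | [Li+].[O-]C(C#C[Si](C)(C)C)=[Cr](=C=O)(=C=O)(=C=O)(=C=O)=C=O | intermediate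
4 | pentacarbonyl[methoxy(trimethylsilylethynyl)carbene]chromium | COC(C#C[Si](C)(C)C)=[Cr](=C=O)(=C=O)(=C=O)(=C=O)=C=O | intermediate
5 | 3-(trimethylsilyl)prop-2-ynal | O=CC#C[Si](C)(C)C | starting material
6 | (3R,4S)-4-methyl-1-(trimethylsilyl)hex-5-en-1-yn-3-ol | C[Si](C)(C)C#C[C@H](O)[C@@H](C)C=C | intermediate
7 | [(3R,4S)-3-methoxy-4-methylhex-5-en-1-yn-1-yl]trimethylsilane | C[Si](C)(C)C#C[C@H](OC)[C@@H](C)C=C | intermediate
8 | B-alkyl-9-borabicyclononane from 7 | C[Si](C)(C)C#C[C@H](OC)[C@@H](C)CCB1C2CCCC1CCC2 | intermediate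
9 | (3S,4R)-4-methoxy-3-methyl-6-(trimethylsilyl)hex-5-yn-1-ol | C[Si](C)(C)C#C[C@H](OC)[C@@H](C)CCO | intermediate
10 | (3S,4R)-4-methoxy-3-methyl-6-(trimethylsilyl)hex-5-ynal | C[Si](C)(C)C#C[C@H](OC)[C@@H](C)CC=O | intermediate
11 | (3S,5S,6R)-6-methoxy-5-methyl-8-(trimethylsilyl)oct-1-en-7-yn-3-ol | C[Si](C)(C)C#C[C@H](OC)[C@@H](C)C[C@H](O)C=C | intermediate
12 | [(3R,4S,6S)-3,6-dimethoxy-4-methyloct-7-en-1-yn-1-yl]trimethylsilane | C[Si](C)(C)C#C[C@H](OC)[C@@H](C)C[C@H](OC)C=C | intermediate
13 | terminal diol from 12 (mixture at the new carbinol) | C[Si](C)(C)C#C[C@H](OC)[C@@H](C)C[C@H](OC)C(O)CO | intermediate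
14 | (2S,4S,5R)-2,5-dimethoxy-4-methyl-7-(trimethylsilyl)hept-6-ynal | C[Si](C)(C)C#C[C@H](OC)[C@@H](C)C[C@H](OC)C=O | intermediate
15 | (3S,4R,5S,7S,8R)-5,8-dimethoxy-3,7-dimethyl-10-(trimethylsilyl)dec-1-en-9-yn-4-ol | C[Si](C)(C)C#C[C@H](OC)[C@@H](C)C[C@H](OC)[C@H](O)[C@@H](C)C=C | intermediate
16 | [(3R,4S,6S,7R,8S)-3,6,7-trimethoxy-4,8-dimethyldec-9-en-1-yn-1-yl]trimethylsilane | C[Si](C)(C)C#C[C@H](OC)[C@@H](C)C[C@H](OC)[C@H](OC)[C@@H](C)C=C | intermediate
17 | terminal diol from 16 (mixture at the new carbinol) | C[Si](C)(C)C#C[C@H](OC)[C@@H](C)C[C@H](OC)[C@H](OC)[C@@H](C)C(O)CO | intermediate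
18 | (2R,3R,4S,6S,7R)-3,4,7-trimethoxy-2,6-dimethyl-9-(trimethylsilyl)non-8-ynal | C[Si](C)(C)C#C[C@H](OC)[C@@H](C)C[C@H](OC)[C@H](OC)[C@@H](C)C=O | intermediate
19 | methyl (2Z,4S,5R,6S,8S,9R)-5,6,9-trimethoxy-2,4,8-trimethyl-11-(trimethylsilyl)undec-2-en-10-ynoate | C[Si](C)(C)C#C[C@H](OC)[C@@H](C)C[C@H](OC)[C@H](OC)[C@@H](C)/C=C(C)\C(=O)OC | intermediate
20 | (2Z,4S,5R,6S,8S,9R)-5,6,9-trimethoxy-2,4,8-trimethyl-11-(trimethylsilyl)undec-2-en-10-yn-1-ol | C[Si](C)(C)C#C[C@H](OC)[C@@H](C)C[C@H](OC)[C@H](OC)[C@@H](C)/C=C(C)\CO | intermediate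
21 | (2Z,4S,5R,6S,8S,9R)-5,6,9-trimethoxy-2,4,8-trimethyl-11-(trimethylsilyl)undec-2-en-10-ynal | C[Si](C)(C)C#C[C@H](OC)[C@@H](C)C[C@H](OC)[C@H](OC)[C@@H](C)/C=C(C)\C=O | intermediate
22 | (R)-4-benzylthiazolidine-2-thione | S=C1N[C@H](Cc2ccccc2)CS1 | starting material
23 | (R)-4-benzyl-3-(methoxyacetyl)thiazolidine-2-thione | COCC(=O)N1[C@H](Cc2ccccc2)CSC1=S | intermediate
24 | (R)-4-benzyl-3-[(2R,3S,4Z,6S,7R,8S,10S,11R)-3-hydroxy-2,7,8,11-tetramethoxy-4,6,10-trimethyl-13-(trimethylsilyl)tridec-4-en-12-ynoyl]thiazolidine-2-thione | C[Si](C)(C)C#C[C@H](OC)[C@@H](C)C[C@H](OC)[C@H](OC)[C@@H](C)/C=C(C)\[C@H](O)[C@@H](OC)C(=O)N1[C@H](Cc2ccccc2)CSC1=S | intermediate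
25 | 3-O-tert-butyldimethylsilyl ether of 24 | C[Si](C)(C)C#C[C@H](OC)[C@@H](C)C[C@H](OC)[C@H](OC)[C@@H](C)/C=C(C)\[C@H](O[Si](C)(C)C(C)(C)C)[C@@H](OC)C(=O)N1[C@H](Cc2ccccc2)CSC1=S | intermediate
26 | (2R,3S,4Z,6S,7R,8S,10S,11R)-3-(tert-butyldimethylsilyloxy)-2,7,8,11-tetramethoxy-4,6,10-trimethyl-13-(trimethylsilyl)tridec-4-en-12-ynal | C[Si](C)(C)C#C[C@H](OC)[C@@H](C)C[C@H](OC)[C@H](OC)[C@@H](C)/C=C(C)\[C@H](O[Si](C)(C)C(C)(C)C)[C@@H](OC)C=O | intermediate
27 | methyl (2Z,4S,5S,6Z,8S,9R,10S,12S,13R)-5-(tert-butyldimethylsilyloxy)-4,9,10,13-tetramethoxy-6,8,12-trimethyl-15-(trimethylsilyl)pentadeca-2,6-dien-14-ynoate | C[Si](C)(C)C#C[C@H](OC)[C@@H](C)C[C@H](OC)[C@H](OC)[C@@H](C)/C=C(C)\[C@H](O[Si](C)(C)C(C)(C)C)[C@@H](OC)/C=C\C(=O)OC | intermediate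
28 | (2Z,4S,5S,6Z,8S,9R,10S,12S,13R)-5-(tert-butyldimethylsilyloxy)-4,9,10,13-tetramethoxy-6,8,12-trimethyl-15-(trimethylsilyl)pentadeca-2,6-dien-14-yn-1-ol | C[Si](C)(C)C#C[C@H](OC)[C@@H](C)C[C@H](OC)[C@H](OC)[C@@H](C)/C=C(C)\[C@H](O[Si](C)(C)C(C)(C)C)[C@@H](OC)/C=C\CO | intermediate
29 | (2Z,4S,5S,6Z,8S,9R,10S,12S,13R)-5-(tert-butyldimethylsilyloxy)-4,9,10,13-tetramethoxy-6,8,12-trimethyl-15-(trimethylsilyl)pentadeca-2,6-dien-14-ynal | C[Si](C)(C)C#C[C@H](OC)[C@@H](C)C[C@H](OC)[C@H](OC)[C@@H](C)/C=C(C)\[C@H](O[Si](C)(C)C(C)(C)C)[C@@H](OC)/C=C\C=O | intermediate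
30 | methyl (2Z,4Z,6S,7S,8Z,10S,11R,12S,14S,15R)-7-(tert-butyldimethylsilyloxy)-6,11,12,15-tetramethoxy-2,8,10,14-tetramethyl-17-(trimethylsilyl)heptadeca-2,4,8-trien-16-ynoate | C[Si](C)(C)C#C[C@H](OC)[C@@H](C)C[C@H](OC)[C@H](OC)[C@@H](C)/C=C(C)\[C@H](O[Si](C)(C)C(C)(C)C)[C@@H](OC)/C=C\C=C(C)/C(=O)OC | intermediate
31 | (2Z,4Z,6S,7S,8Z,10S,11R,12S,14S,15R)-7-(tert-butyldimethylsilyloxy)-6,11,12,15-tetramethoxy-2,8,10,14-tetramethylheptadeca-2,4,8-trien-16-ynoic acid | C#C[C@H](OC)[C@@H](C)C[C@H](OC)[C@H](OC)[C@@H](C)/C=C(C)\[C@H](O[Si](C)(C)C(C)(C)C)[C@@H](OC)/C=C\C=C(C)/C(=O)O | intermediate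
32 | isobutyl carbonic mixed anhydride of 31 | C#C[C@H](OC)[C@@H](C)C[C@H](OC)[C@H](OC)[C@@H](C)/C=C(C)\[C@H](O[Si](C)(C)C(C)(C)C)[C@@H](OC)/C=C\C=C(C)/C(=O)OC(=O)OCC(C)C | intermediate
33 | (2Z,4Z,6S,7S,8Z,10S,11R,12S,14S,15R)-7-(tert-butyldimethylsilyloxy)-6,11,12,15-tetramethoxy-2,8,10,14-tetramethylheptadeca-2,4,8-trien-16-ynamide | C#C[C@H](OC)[C@@H](C)C[C@H](OC)[C@H](OC)[C@@H](C)/C=C(C)\[C@H](O[Si](C)(C)C(C)(C)C)[C@@H](OC)/C=C\C=C(C)/C(N)=O | intermediate
34 | pentacarbonyl[ethynyl(methoxy)carbene]chromium | COC(C#C)=[Cr](=C=O)(=C=O)(=C=O)(=C=O)=C=O | intermediate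
35 | seco alkynyl dienamide chromium methoxycarbene (C7 silyl ether; E enamide) | C#C[C@H](OC)[C@@H](C)C[C@H](OC)[C@H](OC)[C@@H](C)/C=C(C)\[C@H](O[Si](C)(C)C(C)(C)C)[C@@H](OC)/C=C\C=C(C)/C(=O)N/C=C/C(OC)=[Cr](=C=O)(=C=O)(=C=O)(=C=O)=C=O | intermediate
36 | tricarbonylchromium η6-arene complex of 37 (written as its two components) | CO[C@H]1[C@@H](OC)C[C@H](C)[C@@H](OC)c2cc(OC)cc(c2O)NC(=O)/C(C)=C\C=C/[C@H](OC)[C@@H](O[Si](C)(C)C(C)(C)C)/C(C)=C\[C@@H]1C.O=C=[Cr](=C=O)=C=O | intermediate
37 | ansa lactam, C18 methyl ether, C21 phenol, C7 tert-butyldimethylsilyl ether (2Z,4Z,8Z; 6S,7S,10S,11R,12S,14S,15R) | CO[C@H]1[C@@H](OC)C[C@H](C)[C@@H](OC)c2cc(OC)cc(c2O)NC(=O)/C(C)=C\C=C/[C@H](OC)[C@@H](O[Si](C)(C)C(C)(C)C)/C(C)=C\[C@@H]1C | intermediate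
38 | ansa benzoquinone lactam, C7 tert-butyldimethylsilyl ether | CO[C@H]1[C@@H](OC)C[C@H](C)[C@@H](OC)C2=CC(=O)C=C(C2=O)NC(=O)/C(C)=C\C=C/[C@H](OC)[C@@H](O[Si](C)(C)C(C)(C)C)/C(C)=C\[C@@H]1C | intermediate
39 | ansa benzoquinone lactam, free C7 hydroxyl | CO[C@H]1[C@@H](OC)C[C@H](C)[C@@H](OC)C2=CC(=O)C=C(C2=O)NC(=O)/C(C)=C\C=C/[C@H](OC)[C@@H](O)/C(C)=C\[C@@H]1C | intermediate
40 | ansa benzoquinone lactam, C7 N-trichloroacetyl carbamate | CO[C@H]1[C@@H](OC)C[C@H](C)[C@@H](OC)C2=CC(=O)C=C(C2=O)NC(=O)/C(C)=C\C=C/[C@H](OC)[C@@H](OC(=O)NC(=O)C(Cl)(Cl)Cl)/C(C)=C\[C@@H]1C | intermediate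
41 | ansa benzoquinone lactam, C7 carbamate | CO[C@H]1[C@@H](OC)C[C@H](C)[C@@H](OC)C2=CC(=O)C=C(C2=O)NC(=O)/C(C)=C\C=C/[C@H](OC)[C@@H](OC(N)=O)/C(C)=C\[C@@H]1C | intermediate
42 | CNP0109452.1 | CO[C@H]1[C@@H](OC)C[C@H](C)[C@@H](OC)c2cc(O)cc(c2O)NC(=O)/C(C)=C\C=C/[C@H](OC)[C@@H](OC(N)=O)/C(C)=C\[C@@H]1C | target

## Step count and least certain steps

Total: 30 steps. Longest linear sequence: 28 steps (steps 2–14 and 16–30, from 5 to 42); steps 1 and 15 prepare 4 and 23.

**Step 26 (key step, proposed new method).**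
- Most likely failure: after alkyne insertion the vinylcarbene intermediate closes to a five-membered ring without taking up CO, the usual course for donor-substituted aminovinyl carbenes. Intermolecular insertion leading to oligomers is the second risk. Both arise because CO insertion must outrun competing closures while the chain ends meet only rarely.
- Fallback (known reactions only), from 30 back to 37: K2CO3 in MeOH removes the alkynyl silyl group to give the terminal alkyne ester F1. An intermolecular Dötz benzannulation of F1 with pentacarbonyl[methoxy((E)-2-trimethylsilylvinyl)carbene]chromium, a storable stand-in for the parent vinyl complex whose silicon ends on the phenol oxygen and is lost on work-up, gives the 2-substituted 4-methoxyphenol F2. Azo coupling with benzenediazonium tetrafluoroborate at the only free ortho position (C20) gives the azo phenol F3. Na2S2O4 cleaves the azo group to the aminophenol ester F4, and LiOH gives the amino acid F5. Macrolactamisation of F5 (bis(2-oxo-3-oxazolidinyl)phosphinic chloride, i-Pr2NEt, high dilution) returns to the route at 37.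

**Step 25.**
- Most likely failure: the amidate attacks the carbene carbon and displaces methoxide instead of adding at the β-carbon, or the complex decomposes under fluoride, because the amide is a much weaker and harder nucleophile than the amines for which this addition is routine.
- Fallback, from 4 and 31 back to 35: ammonia adds to 4 with loss of silicon to give the primary β-aminovinyl carbene F7; acid 31 is converted with 1-chloro-N,N,2-trimethylpropenylamine into the acid chloride F6; N-acylation of F7 with F6 (pyridine, 4-dimethylaminopyridine) gives 35.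

**Step 6.**
- Most likely failure: poor facial discrimination by the catalyst on an unhindered β-branched aliphatic aldehyde, leaving C12 epimers that are hard to separate.
- Fallback, from 10 back to 14: Horner–Wadsworth–Emmons reaction with triethyl phosphonoacetate gives the E-enoate F8, and i-Bu2AlH gives the E-allylic alcohol F9. Sharpless epoxidation with D-(−)-diethyl tartrate gives the (2R,3R)-epoxy alcohol F10. Ti(Oi-Pr)4-mediated opening with methanol at the carbon remote from the hydroxymethyl group, with inversion, gives the methoxy diol F11, and NaIO4 cleaves it to 14.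

**Step 22.**
- Most likely failure: Z to E isomerisation of the γ-alkoxy (Z)-enal before or during the olefination, and incomplete Z selectivity in forming the trisubstituted alkene; either would erode the (2Z,4Z) geometry.
- Fallback, from 26 back to 30: Corey–Fuchs reaction (CBr4, PPh3) gives the dibromoalkene F12. Treatment with n-BuLi and then N,N-dimethylformamide gives the ynal F13. Still–Gennari olefination gives the (Z)-enyne ester F14. Zinc activated with Cu(OAc)2 and AgNO3 reduces only the conjugated triple bond to the cis alkene, leaving the silylalkyne, and gives 30.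

**Step 29.**
- Most likely failure: during removal of the trichloroacetyl group a nucleophile adds to the quinone, or the acyl isocyanate also acylates the anilide nitrogen.
- Fallback, from 39 back to 41: NaOCN with CF3CO2H in CH2Cl2 generates cyanic acid, which adds to the C7 hydroxyl and gives 41 directly with no base treatment.

Further compounds
F1 | step 26 | methyl (2Z,4Z,6S,7S,8Z,10S,11R,12S,14S,15R)-7-(tert-butyldimethylsilyloxy)-6,11,12,15-tetramethoxy-2,8,10,14-tetramethylheptadeca-2,4,8-trien-16-ynoate | C#C[C@H](OC)[C@@H](C)C[C@H](OC)[C@H](OC)[C@@H](C)/C=C(C)\[C@H](O[Si](C)(C)C(C)(C)C)[C@@H](OC)/C=C\C=C(C)/C(=O)OC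
F2 | step 26 | seco ester with 2-hydroxy-5-methoxyphenyl group at C15 | COc1ccc(O)c(c1)[C@H](OC)[C@@H](C)C[C@H](OC)[C@H](OC)[C@@H](C)/C=C(C)\[C@H](O[Si](C)(C)C(C)(C)C)[C@@H](OC)/C=C\C=C(C)/C(=O)OC
F3 | step 26 | seco ester with 2-hydroxy-5-methoxy-3-(phenyldiazenyl)phenyl group at C15 | COc1cc(/N=N/c2ccccc2)c(O)c(c1)[C@H](OC)[C@@H](C)C[C@H](OC)[C@H](OC)[C@@H](C)/C=C(C)\[C@H](O[Si](C)(C)C(C)(C)C)[C@@H](OC)/C=C\C=C(C)/C(=O)OC
F4 | step 26 | seco ester with 3-amino-2-hydroxy-5-methoxyphenyl group at C15 | COc1cc(N)c(O)c(c1)[C@H](OC)[C@@H](C)C[C@H](OC)[C@H](OC)[C@@H](C)/C=C(C)\[C@H](O[Si](C)(C)C(C)(C)C)[C@@H](OC)/C=C\C=C(C)/C(=O)OC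
F5 | step 26 | seco amino acid with 3-amino-2-hydroxy-5-methoxyphenyl group at C15 | COc1cc(N)c(O)c(c1)[C@H](OC)[C@@H](C)C[C@H](OC)[C@H](OC)[C@@H](C)/C=C(C)\[C@H](O[Si](C)(C)C(C)(C)C)[C@@H](OC)/C=C\C=C(C)/C(=O)O
F6 | step 25 | acid chloride of 31 | C#C[C@H](OC)[C@@H](C)C[C@H](OC)[C@H](OC)[C@@H](C)/C=C(C)\[C@H](O[Si](C)(C)C(C)(C)C)[C@@H](OC)/C=C\C=C(C)/C(Cl)=O
F7 | step 25 | pentacarbonyl[(2Z)-3-amino-1-methoxyprop-2-enylidene]chromium | COC(/C=C\N)=[Cr](=C=O)(=C=O)(=C=O)(=C=O)=C=O
F8 | step 6 | ethyl (2E,5S,6R)-6-methoxy-5-methyl-8-(trimethylsilyl)oct-2-en-7-ynoate | C[Si](C)(C)C#C[C@H](OC)[C@@H](C)C/C=C/C(=O)OCC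
F9 | step 6 | (2E,5S,6R)-6-methoxy-5-methyl-8-(trimethylsilyl)oct-2-en-7-yn-1-ol | C[Si](C)(C)C#C[C@H](OC)[C@@H](C)C/C=C/CO
F10 | step 6 | (2R,3R)-epoxy alcohol from F9 | C[Si](C)(C)C#C[C@H](OC)[C@@H](C)C[C@H]1O[C@@H]1CO
F11 | step 6 | (2R,3S,5S,6R)-3,6-dimethoxy-5-methyl-8-(trimethylsilyl)oct-7-yne-1,2-diol | C[Si](C)(C)C#C[C@H](OC)[C@@H](C)C[C@H](OC)[C@H](O)CO
F12 | step 22 | 1,1-dibromoalkene from 26 | C[Si](C)(C)C#C[C@H](OC)[C@@H](C)C[C@H](OC)[C@H](OC)[C@@H](C)/C=C(C)\[C@H](O[Si](C)(C)C(C)(C)C)[C@@H](OC)C=C(Br)Br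
F13 | step 22 | C3 ynal with C4–C5 triple bond | C[Si](C)(C)C#C[C@H](OC)[C@@H](C)C[C@H](OC)[C@H](OC)[C@@H](C)/C=C(C)\[C@H](O[Si](C)(C)C(C)(C)C)[C@@H](OC)C#CC=O
F14 | step 22 | methyl (2Z)-enyne ester with C4–C5 triple bond | C[Si](C)(C)C#C[C@H](OC)[C@@H](C)C[C@H](OC)[C@H](OC)[C@@H](C)/C=C(C)\[C@H](O[Si](C)(C)C(C)(C)C)[C@@H](OC)C#C/C=C(C)\C(=O)OC
F0 | step 29 | none | none
A1 | alternative 1 | eight-membered cyclic silaketal with the Z C8–C9 alkene | COc1cc(Br)c(OC)c(c1)[C@H](OC)[C@@H](C)C[C@H](OC)[C@@H]2O[Si](C(C)C)(C(C)C)O[C@H]([C@H](COCc3ccc(OC)cc3)OC)/C(C)=C\[C@@H]2C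
A2 | alternative 1 | diisopropylsilylene-tethered diene | COc1cc(Br)c(OC)c(c1)[C@H](OC)[C@@H](C)C[C@H](OC)[C@H](O[Si](C(C)C)(C(C)C)O[C@H]([C@H](COCc3ccc(OC)cc3)OC)C(C)=C)[C@@H](C)C=C
A3 | alternative 2 | macrocyclic 4,5-didehydro enyne lactam | CO[C@H]1[C@@H](OC)C[C@H](C)[C@@H](OC)c2cc(OC)cc(c2OC)NC(=O)/C(C)=C\C#C[C@H](OC)[C@@H](O[Si](CC)(CC)CC)/C(C)=C\[C@@H]1C
A4 | alternative 2 | methyl-capped diyne anilide | COc1cc(NC(=O)/C(C)=C\C#CC)c(OC)c(c1)[C@H](OC)[C@@H](C)C[C@H](OC)[C@H](OC)[C@@H](C)/C=C(C)\[C@H](O[Si](CC)(CC)CC)[C@@H](OC)C#CC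
A5 | alternative 3 | protected macrolactam (C7 silyl ether, hydroquinone dimethyl ether) | CO[C@H]1[C@@H](OC)C[C@H](C)[C@@H](OC)c2cc(OC)cc(c2OC)NC(=O)/C(C)=C\C=C/[C@H](OC)[C@@H](O[Si](C)(C)C(C)(C)C)/C(C)=C\[C@@H]1C
A6 | alternative 3 | aryl bromide primary dienamide | COc1cc(Br)c(OC)c(c1)[C@H](OC)[C@@H](C)C[C@H](OC)[C@H](OC)[C@@H](C)/C=C(C)\[C@H](O[Si](C)(C)C(C)(C)C)[C@@H](OC)/C=C\C=C(C)/C(N)=O
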